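**Retrosynthetic overview**

1. Numbering: oxolan-2-one ring O1, C2 (C=O), C3, C4 (CHOH), C5 (C–Me); side chain C6 (CH2), C7 (C(Me)OH), C8–C23 (hexadecyl). Ring atom C5 and side-chain atom C7 are both methyl-bearing tertiary C–O carbons, 1,3-anti across the C6 methylene, so C4–C5–C6–C7–C8 is a hidden C2-symmetric unit, (2S,4S)-2,4-dimethylpentane-1,2,4,5-tetraol.
2. The lactone ring, the only ring of the target, is closed last (C5–O onto the C2 ester), after the C3–C4 bond is made by a chelation-controlled acetate aldol on the C4 aldehyde.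
3. C8–C9 is made by copper-catalysed opening of a C7/C8 epoxide with the pentadecyl Grignard reagent; the two ends of the tetraol are told apart by mono-benzylidenation.
4. The tetraol comes from hydride opening of the C2-symmetric bis-epoxide made by a two-directional double titanium–tartrate epoxidation of 2,4-dimethylenepentane-1,5-diol; the two oxiranes are transient rings.
5. The diene diol comes from DABCO coupling of methyl acrylate with methyl 2-(bromomethyl)acrylate, then ester reduction.

Key step: step 3

Remark on the chemistry: the benzylidene acetal carbon in 9, 10, 11, 14 and 15 forms in both configurations. It becomes the benzyl CH2 in step 9, so the epimer mixture is carried on and the SMILES leave this centre undefined.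

**Route**

Step 1
Reactants: 1 methyl 2-(bromomethyl)acrylate; 2 methyl acrylate
Product: 4 dimethyl 2,4-dimethylenepentanedioate, via allylammonium bromide 3 (not isolated)
Conditions: DABCO (2.2 equiv), THF/H2O (1:1), rt; then 2 (3 equiv), rt
Reagents that add atoms: none
Why: In this Morita–Baylis–Hillman-type coupling DABCO turns 1 into allylammonium salt 3, the DABCO–acrylate zwitterionic enolate adds to it in SN2' fashion, and E1cB loss of DABCO restores the second methylene to give the 1,4-diene.

Step 2
Reactants: 4 dimethyl 2,4-dimethylenepentanedioate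
Product: 5 2,4-dimethylenepentane-1,5-diol
Conditions: i-Bu2AlH (4.5 equiv), CH2Cl2, −78 to 0 °C; aq. potassium sodium tartrate
Reagents that add atoms: none
Why: Aluminium hydride 1,2-reduction of both 2-substituted acrylate esters should give the bis-allylic diol without conjugate reduction.

Step 3
Reactants: 5 2,4-dimethylenepentane-1,5-diol
Product: 7 [(2S)-2-{[(2S)-2-(hydroxymethyl)oxiran-2-yl]methyl}oxiran-2-yl]methanol, via mono-epoxide 6 (not isolated)
Conditions: Ti(OiPr)4 (20 mol%), L-(+)-diethyl tartrate (24 mol%), t-BuOOH (4 equiv, isooctane), powdered 4 Å molecular sieves, CH2Cl2, −20 °C; non-aqueous work-up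
Reagents that add atoms: tert-butyl hydroperoxide, CC(C)(C)OO
Why: Each allylic hydroxyl exchanges onto the dimeric titanium tartrate beside an η2-bound tert-butyl peroxide, and the distal peroxide oxygen passes to the alkene in a concerted spiro transition state, giving first mono-epoxide 6 and then 7. The closest known reaction type is the Katsuki–Sharpless asymmetric epoxidation of 2-substituted (methallyl-type) allylic alcohols, applied here in two directions. Each oxirane is closed by this single three-membered oxygen-atom transfer, both C–O bonds of a ring forming together, and neither oxirane is a ring of the target. The two new quaternary stereocentres (later C5 and C7) are set by the L-(+)-tartrate ligand, which by the usual mnemonic (CH2OH at the lower right, oxygen from the bottom face) should give S at each centre, the same sense that makes (S)-2-methylglycidol from methallyl alcohol. The step needs enantioface selectivity at two 1,1-disubstituted alkenes whose substituents (CH2OH and CH2R) differ little in size, and it is secured by the allylic hydroxyl on each alkene, which anchors the substrate to the chiral titanium centre. Because the two transfers are independent, a facial error leads mainly to the meso R,S isomer, a removable diastereomer, so the C2-symmetric product should be enriched in enantiomeric purity.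

Step 4
Reactants: 7 (S,S)-bis-epoxy diol
Product: 8 (2S,4S)-2,4-dimethylpentane-1,2,4,5-tetraol
Conditions: LiAlH4 (3 equiv), THF, 0 °C to rt; Fieser work-up
Reagents that add atoms: none
Why: Hydride SN2 opening of each 2,2-disubstituted oxirane at its unsubstituted CH2 turns that carbon into a methyl group and leaves both tertiary C–O bonds, so both stereocentres are kept.

Step 5
Reactants: 8 (2S,4S)-2,4-dimethylpentane-1,2,4,5-tetraol
Product: 9 (2S)-2-methyl-3-[(4S)-4-methyl-2-phenyl-1,3-dioxolan-4-yl]propane-1,2-diol
Conditions: PhCH(OMe)2 (1.0 equiv), camphorsulfonic acid (5 mol%), DMF, 50 °C, reduced pressure; recovered 8 and bis-acetal re-equilibrated with acid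
Reagents that add atoms: benzaldehyde dimethyl acetal, COC(OC)c1ccccc1
Why: Acid-catalysed transacetalisation under thermodynamic control closes a five-membered dioxolane on one primary/tertiary 1,2-diol, and since the two diol ends are homotopic through the C2 axis any mono-acetal is the same compound, so this statistical step differentiates the termini without touching a backbone stereocentre.

Step 6
Reactants: 9 mono-benzylidene acetal diol
Product: 11 (4S)-4-methyl-4-{[(2S)-2-methyloxiran-2-yl]methyl}-2-phenyl-1,3-dioxolane, via tosylate 10 (not isolated)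
Conditions: TsCl (1.1 equiv), Et3N, Bu2SnO (2 mol%), CH2Cl2, 0 °C to rt; then K2CO3, MeOH, rt
Reagents that add atoms: none
Why: Primary-selective sulfonylation of the 1,2-diol (tin-acetal catalysis) followed by intramolecular Williamson closure (3-exo-tet) by the tertiary alkoxide gives the 2,2-disubstituted oxirane, and the C7–O bond is never broken so its configuration is retained.

Step 7
Reactants: 11 epoxide acetal; 12 1-bromopentadecane
Product: 14 (2R)-2-methyl-1-[(4S)-4-methyl-2-phenyl-1,3-dioxolan-4-yl]octadecan-2-ol, via pentadecylmagnesium bromide 13 (not isolated)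
Conditions: 12, Mg, THF, 50 °C; then CuI (10 mol%), 11, THF, −30 to 0 °C; aq. NH4Cl
Reagents that add atoms: none
Why: Copper-catalysed Grignard opening of the 2,2-disubstituted terminal epoxide by SN2 attack at its unsubstituted CH2 joins C8 to the pentadecyl chain and leaves the tertiary carbinol centre untouched.

Step 8
Reactants: 14 tertiary alcohol acetal
Product: 15 triethyl({(2R)-2-methyl-1-[(4S)-4-methyl-2-phenyl-1,3-dioxolan-4-yl]octadecan-2-yl}oxy)silane
Conditions: Et3SiOTf (1.3 equiv), 2,6-lutidine, CH2Cl2, −78 to −40 °C
Reagents that add atoms: triethylsilyl trifluoromethanesulfonate, CC[Si](CC)(CC)OS(=O)(=O)C(F)(F)F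
Why: Silylation of the hindered tertiary alcohol with the silyl triflate masks the C7 hydroxyl, which would otherwise close a five-membered lactol on the C4 aldehyde of step 10, and low temperature with a small excess should leave the benzylidene acetal intact.

Step 9
Reactants: 15 silyl ether acetal
Product: 16 (2S,4R)-2-(benzyloxy)-2,4-dimethyl-4-[(triethylsilyl)oxy]icosan-1-ol
Conditions: i-Bu2AlH (3 equiv), CH2Cl2, −78 to 0 °C; aq. potassium sodium tartrate
Reagents that add atoms: none
Why: In this regioselective reductive opening of a benzylidene acetal, aluminium binds the less hindered primary oxygen, the acetal C–O bond to it breaks, and hydride reduces the oxocarbenium ion on the tertiary oxygen, giving the tertiary benzyl ether and the free primary alcohol.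

Step 10
Reactants: 16 primary alcohol
Product: 17 (2S,4R)-2-(benzyloxy)-2,4-dimethyl-4-[(triethylsilyl)oxy]icosanal
Conditions: Dess–Martin periodinane, pyridine, CH2Cl2, 0 °C to rt
Reagents that add atoms: none
Why: Dess–Martin oxidation of the neopentyl-type primary alcohol gives the aldehyde, whose alpha carbon is quaternary and so cannot epimerise.

Step 11
Reactants: 17 alpha-benzyloxy aldehyde
Product: 18 methyl (3S,4S,6R)-4-(benzyloxy)-3-hydroxy-4,6-dimethyl-6-[(triethylsilyl)oxy]docosanoate
Conditions: MgBr2·OEt2 (3 equiv), CH2Cl2, −78 °C; then ketene silyl acetal (2 equiv), −78 to −30 °C; 1 M HCl work-up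
Reagents that add atoms: 1-(tert-butyldimethylsilyloxy)-1-methoxyethene, C=C(OC)O[Si](C)(C)C(C)(C)C
Why: In this chelation-controlled Mukaiyama aldol addition MgBr2 holds the aldehyde oxygen and the alpha benzyloxy oxygen in a five-membered chelate, and the ketene silyl acetal attacks the face carrying the small methyl group, anti to the branched C6 chain, which should set the new carbinol (target C4) as S, syn to the C5 oxygen.

Step 12
Reactants: 18 aldol adduct
Product: 20 (4S,5S)-4-hydroxy-5-methyl-5-{(2R)-2-methyl-2-[(triethylsilyl)oxy]octadecyl}oxolan-2-one, via dihydroxy ester 19 (not isolated)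
Conditions: H2 (1 atm), Pd(OH)2/C, EtOAc, rt; filter; then pyridinium p-toluenesulfonate (cat.), toluene, 40 °C
Reagents that add atoms: none
Why: Hydrogenolysis cleaves the tertiary benzyl ether at its benzylic C–O bond to free the C5 hydroxyl, which closes the five-membered lactone ring onto the methyl ester by acid-catalysed 5-exo-trig acyl substitution (Thorpe–Ingold assisted) without touching any stereocentre.

Step 13
Reactants: 20 silyl-protected lactone
Product: 21 (4S,5S)-4-hydroxy-5-[(2R)-2-hydroxy-2-methyloctadecyl]-5-methyloxolan-2-one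
Conditions: HF·pyridine, pyridine, THF, 0 °C to rt
Reagents that add atoms: none
Why: Fluoride cleavage of the tertiary triethylsilyl ether under buffered, non-basic conditions should free the C7 hydroxyl without beta-elimination of the C4 hydroxyl to the butenolide.

**Compound list**

1 | methyl 2-(bromomethyl)acrylate | C=C(CBr)C(=O)OC | starting material
2 | methyl acrylate | C=CC(=O)OC | starting material
3 | 1-[2-(methoxycarbonyl)prop-2-en-1-yl]-4-aza-1-azoniabicyclo[2.2.2]octane bromide | C=C(C[N+]12CCN(CC1)CC2)C(=O)OC.[Br-] | intermediate (not isolated)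
4 | dimethyl 2,4-dimethylenepentanedioate | C=C(CC(=C)C(=O)OC)C(=O)OC | intermediate
5 | 2,4-dimethylenepentane-1,5-diol | C=C(CO)CC(=C)CO | intermediate
6 | 2-{[(2S)-2-(hydroxymethyl)oxiran-2-yl]methyl}prop-2-en-1-ol | C=C(CO)C[C@]1(CO)CO1 | intermediate (not isolated)
7 | [(2S)-2-{[(2S)-2-(hydroxymethyl)oxiran-2-yl]methyl}oxiran-2-yl]methanol | OC[C@@]1(OC1)C[C@]1(CO)CO1 | intermediate
8 | (2S,4S)-2,4-dimethylpentane-1,2,4,5-tetraol | OC[C@@](C)(O)C[C@](O)(CO)C | intermediate
9 | (2S)-2-methyl-3-[(4S)-4-methyl-2-phenyl-1,3-dioxolan-4-yl]propane-1,2-diol (acetal epimers) | OC[C@@](C)(O)C[C@@]1(C)COC(c2ccccc2)O1 | intermediate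
10 | (2S)-2-hydroxy-2-methyl-3-[(4S)-4-methyl-2-phenyl-1,3-dioxolan-4-yl]propyl 4-methylbenzenesulfonate | Cc1ccc(cc1)S(=O)(=O)OC[C@@](C)(O)C[C@@]1(C)COC(c2ccccc2)O1 | intermediate (not isolated)
11 | (4S)-4-methyl-4-{[(2S)-2-methyloxiran-2-yl]methyl}-2-phenyl-1,3-dioxolane | C1O[C@@]1(C)C[C@@]1(C)COC(c2ccccc2)O1 | intermediate
12 | 1-bromopentadecane | CCCCCCCCCCCCCCCBr | starting material
13 | pentadecylmagnesium bromide | CCCCCCCCCCCCCCC[Mg]Br | intermediate (not isolated)
14 | (2R)-2-methyl-1-[(4S)-4-methyl-2-phenyl-1,3-dioxolan-4-yl]octadecan-2-ol | CCCCCCCCCCCCCCCC[C@@](C)(O)C[C@@]1(C)COC(c2ccccc2)O1 | intermediate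
15 | triethyl({(2R)-2-methyl-1-[(4S)-4-methyl-2-phenyl-1,3-dioxolan-4-yl]octadecan-2-yl}oxy)silane | CCCCCCCCCCCCCCCC[C@@](C)(O[Si](CC)(CC)CC)C[C@@]1(C)COC(c2ccccc2)O1 | intermediate
16 | (2S,4R)-2-(benzyloxy)-2,4-dimethyl-4-[(triethylsilyl)oxy]icosan-1-ol | CCCCCCCCCCCCCCCC[C@@](C)(O[Si](CC)(CC)CC)C[C@@](C)(CO)OCc1ccccc1 | intermediate
17 | (2S,4R)-2-(benzyloxy)-2,4-dimethyl-4-[(triethylsilyl)oxy]icosanal | CCCCCCCCCCCCCCCC[C@@](C)(O[Si](CC)(CC)CC)C[C@@](C)(C=O)OCc1ccccc1 | intermediate
18 | methyl (3S,4S,6R)-4-(benzyloxy)-3-hydroxy-4,6-dimethyl-6-[(triethylsilyl)oxy]docosanoate | CCCCCCCCCCCCCCCC[C@@](C)(O[Si](CC)(CC)CC)C[C@@](C)([C@@H](O)CC(=O)OC)OCc1ccccc1 | intermediate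
19 | methyl (3S,4S,6R)-3,4-dihydroxy-4,6-dimethyl-6-[(triethylsilyl)oxy]docosanoate | CCCCCCCCCCCCCCCC[C@@](C)(O[Si](CC)(CC)CC)C[C@](C)(O)[C@@H](O)CC(=O)OC | intermediate (not isolated)
20 | (4S,5S)-4-hydroxy-5-methyl-5-{(2R)-2-methyl-2-[(triethylsilyl)oxy]octadecyl}oxolan-2-one | CCCCCCCCCCCCCCCC[C@@](C)(O[Si](CC)(CC)CC)C[C@]1(C)OC(=O)C[C@@H]1O | intermediate
21 | (4S,5S)-4-hydroxy-5-[(2R)-2-hydroxy-2-methyloctadecyl]-5-methyloxolan-2-one | CCCCCCCCCCCCCCCC[C@@](C)(O)C[C@]1(C)OC(=O)C[C@@H]1O | target

**Step count and risks**

Total step count: 13. Longest linear sequence: 13 steps (1 and 2 to 21); 1-bromopentadecane 12 enters in step 7.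

Steps most likely to fail:

- **Step 3 (double epoxidation).** The bis-allylic diol and the epoxy diol products may bridge or chelate titanium and displace tartrate, so that turnover stalls at the mono-epoxide and facial selectivity erodes. The 2,2-disubstituted oxiranes may also be opened by isopropoxide during the long reaction, or lost in isolation of the water-soluble product. The fallback runs the same epoxidation one alkene at a time on lipophilic mono-ols; it sets out from 5 and comes back to the route at 9. Diol 5 would be mono-silylated (NaH, 1 equiv, then t-BuPh2SiCl, THF) to the mono-silyl ether F1. One Katsuki–Sharpless epoxidation with the L-(+)-tartrate catalyst should give the (S)-epoxy alcohol F2. LiAlH4 would open the oxirane to the 1,2-diol F3, and PhCH(OMe)2 with acid would close the benzylidene acetal F4. Bu4NF would free the second allylic alcohol F5, and a second epoxidation with the same catalyst should give the epoxy alcohol F6. LiAlH4 then gives 9. This variant also bypasses the statistical step 5.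

- **Step 5 (mono-benzylidenation).** The reversible acetalisation may run on to the bis-acetal or scramble between the dioxolane and larger-ring acetals, so that little mono-acetal is obtained per pass. The fallback differentiates the ends by irreversible, primary-selective mono-sulfonylation instead; it sets out from 8 and comes back to the route at 10. Tetraol 8 would be treated with TsCl (1 equiv), Bu2SnO (cat.) and Et3N in MeCN to give the monotosylate F7, with unreacted 8 recycled. The remaining 1,2-diol would then be closed to the benzylidene acetal with PhCH(OMe)2 and pyridinium p-toluenesulfonate to give 10, which is cyclised to 11 with K2CO3 in MeOH as in the second stage of step 6.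

- **Step 11 (aldol addition).** Facial selectivity may be poor if the magnesium chelate is incomplete (open Felkin–Anh addition leads to the C4 epimer) or if the chelate discriminates weakly between the methyl group and the C6 methylene. The fallback is reagent-controlled allylation followed by oxidative cleavage; it sets out from 17 and comes back to the route at 20. Aldehyde 17 would undergo Brown allylation with (−)-B-allyldiisopinocampheylborane (the reagent derived from (+)-α-pinene; Et2O, −78 °C, then NaOH/H2O2), which adds to the Si face of aldehydes and should give the homoallylic alcohol F8. Lemieux–Johnson cleavage (OsO4 cat., NaIO4, 2,6-lutidine, dioxane/H2O) would give the beta-hydroxy aldehyde F9, and Pinnick oxidation (NaClO2, NaH2PO4, 2-methyl-2-butene) the beta-hydroxy acid F10. Hydrogenolysis over Pd(OH)2/C would give the dihydroxy acid F11, which should lactonise to 20.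

**Further compounds**

F1 | step 3 | 2-{2-[(tert-butyldiphenylsilyloxy)methyl]prop-2-en-1-yl}prop-2-en-1-ol | C=C(CO)CC(=C)CO[Si](c1ccccc1)(c1ccccc1)C(C)(C)C
F2 | step 3 | [(2S)-2-{2-[(tert-butyldiphenylsilyloxy)methyl]prop-2-en-1-yl}oxiran-2-yl]methanol | OC[C@@]1(OC1)CC(=C)CO[Si](c1ccccc1)(c1ccccc1)C(C)(C)C
F3 | step 3 | (2S)-4-[(tert-butyldiphenylsilyloxy)methyl]-2-methylpent-4-ene-1,2-diol | OC[C@@](C)(O)CC(=C)CO[Si](c1ccccc1)(c1ccccc1)C(C)(C)C
F4 | step 3 | tert-butyl(diphenyl){[2-({(4S)-4-methyl-2-phenyl-1,3-dioxolan-4-yl}methyl)prop-2-en-1-yl]oxy}silane | C=C(CO[Si](c1ccccc1)(c1ccccc1)C(C)(C)C)C[C@@]1(C)COC(c2ccccc2)O1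
F5 | step 3 | 2-{[(4S)-4-methyl-2-phenyl-1,3-dioxolan-4-yl]methyl}prop-2-en-1-ol | C=C(CO)C[C@@]1(C)COC(c2ccccc2)O1
F6 | step 3 | [(2S)-2-{[(4S)-4-methyl-2-phenyl-1,3-dioxolan-4-yl]methyl}oxiran-2-yl]methanol | OC[C@@]1(OC1)C[C@@]1(C)COC(c2ccccc2)O1
F7 | step 5 | (2S,4S)-2,4,5-trihydroxy-2,4-dimethylpentyl 4-methylbenzenesulfonate | Cc1ccc(cc1)S(=O)(=O)OC[C@@](C)(O)C[C@](O)(CO)C
F8 | step 11 | (4S,5S,7R)-5-(benzyloxy)-5,7-dimethyl-7-[(triethylsilyl)oxy]tricos-1-en-4-ol | CCCCCCCCCCCCCCCC[C@@](C)(O[Si](CC)(CC)CC)C[C@@](C)([C@@H](O)CC=C)OCc1ccccc1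
F9 | step 11 | (3S,4S,6R)-4-(benzyloxy)-3-hydroxy-4,6-dimethyl-6-[(triethylsilyl)oxy]docosanal | CCCCCCCCCCCCCCCC[C@@](C)(O[Si](CC)(CC)CC)C[C@@](C)([C@@H](O)CC=O)OCc1ccccc1
F10 | step 11 | (3S,4S,6R)-4-(benzyloxy)-3-hydroxy-4,6-dimethyl-6-[(triethylsilyl)oxy]docosanoic acid | CCCCCCCCCCCCCCCC[C@@](C)(O[Si](CC)(CC)CC)C[C@@](C)([C@@H](O)CC(=O)O)OCc1ccccc1
F11 | step 11 | (3S,4S,6R)-3,4-dihydroxy-4,6-dimethyl-6-[(triethylsilyl)oxy]docosanoic acid | CCCCCCCCCCCCCCCC[C@@](C)(O[Si](CC)(CC)CC)C[C@](C)(O)[C@@H](O)CC(=O)O
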